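## Retrosynthetic overview

1. The last bond made is the C7–O–C1' aryl ether: target = 7-hydroxy-8-methoxycoumarin (21) + side-chain diol tosylate (13).
2. 13 comes from an epoxy tosylate butyrolactone (12): the anti 2',3'-diol by invertive hydrolysis of a Sharpless epoxide, the cis α-methyl lactone by hydrogenation of a butenolide.
3. The butenolide is closed by ring-closing metathesis of the methacrylate of a vinyl carbinol (key ring closure); its dienediol precursor 7 comes from (R)-epichlorohydrin via (R)-hex-1-en-5-yn-3-ol and Negishi carboalumination.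
4. Coumarin 21 is made in a parallel branch from 2-methoxyresorcinol; its pyranone ring is also closed by ring-closing metathesis (2-vinylphenyl acrylate).
5. Ring order: butenolide (step 7, saturated in step 8) and coumarin (step 14) are formed independently; the two halves are joined in the final step.

Assumption: side-chain carbons are called C1' (ArOCH2) to C8' (lactone C=O), with the methyls on C3' and C7'.

## Route

Step 1
Reactants: 1 (R)-epichlorohydrin
Product: 2 (2R)-1-chloro-5-(trimethylsilyl)pent-4-yn-2-ol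
Conditions: TMS-acetylene, n-BuLi, THF, −78 °C; BF3·OEt2; then 1, −78 °C
Reagents that add atoms: ethynyltrimethylsilane C#C[Si](C)(C)C
Why: BF3-promoted acetylide opening of the epoxide (Yamaguchi alkynylation) occurs only at the unsubstituted carbon, so the stereocentre of 1 (future C5') is carried over untouched.

Step 2
Reactants: 2 (2R)-1-chloro-5-(trimethylsilyl)pent-4-yn-2-ol
Product: 5 (3R)-hex-1-en-5-yn-3-ol, via silylalkynyl oxirane 3 (not isolated), via silyl enynol 4 (not isolated)
Conditions: Me3S+ I− (4 equiv), n-BuLi (3.9 equiv), THF, −20 °C → rt; then MeOH, K2CO3, rt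
Reagents that add atoms: trimethylsulfonium iodide C[S+](C)C.[I-]
Why: Excess dimethylsulfonium methylide closes the chlorohydrin to the epoxide, opens it at CH2 and eliminates Me2S (one-carbon epoxide-to-allylic-alcohol homologation), then methanolysis cleaves the C–Si bond; the carbinol centre is not involved.

Step 3
Reactants: 5 (3R)-hex-1-en-5-yn-3-ol
Product: 7 (2E,5R)-3-methylhepta-2,6-diene-1,5-diol, via alkenylalane 6 (not isolated)
Conditions: Me3Al (3 equiv), Cp2ZrCl2 (0.3 equiv), CH2Cl2, 0 °C → rt; evaporate; n-BuLi, THF, −78 °C; (CH2O)n, → rt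
Reagents that add atoms: trimethylaluminium C[Al](C)C; paraformaldehyde (as formaldehyde) C=O
Why: Negishi Zr-catalysed carboalumination adds Me and Al syn across the alkyne with Me on the internal carbon, so trapping the alanate with formaldehyde gives only the E trisubstituted allylic alcohol.

Step 4
Reactants: 7 (2E,5R)-3-methylhepta-2,6-diene-1,5-diol
Product: 8 [(2S,3S)-3-[(2R)-2-hydroxybut-3-en-1-yl]-3-methyloxiran-2-yl]methanol
Conditions: Ti(OiPr)4 (0.2 equiv), L-(+)-DET (0.25 equiv), t-BuOOH (1.3 equiv), 4 Å MS, CH2Cl2, −25 °C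
Reagents that add atoms: tert-butyl hydroperoxide CC(C)(C)OO
Why: Sharpless asymmetric epoxidation with L-(+)-tartrate gives the 2S,3S epoxide of the E allylic alcohol (as for geraniol), and the R vinyl carbinol is the slow-reacting partner for this tartrate, so its terminal alkene is left alone.

Step 5
Reactants: 8 [(2S,3S)-3-[(2R)-2-hydroxybut-3-en-1-yl]-3-methyloxiran-2-yl]methanol
Product: 9 [(2S,3S)-3-[(2R)-2-hydroxybut-3-en-1-yl]-3-methyloxiran-2-yl]methyl 4-methylbenzenesulfonate
Conditions: TsCl (1.05 equiv), Et3N, DMAP (cat.), CH2Cl2, −20 → 0 °C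
Reagents that add atoms: 4-methylbenzenesulfonyl chloride Cc1ccc(cc1)S(=O)(=O)Cl
Why: Sulfonylation is much faster at the primary than at the secondary hydroxyl; the tosylate both blocks O1' and activates C1' for the later ether formation.

Step 6
Reactants: 9 [(2S,3S)-3-[(2R)-2-hydroxybut-3-en-1-yl]-3-methyloxiran-2-yl]methyl 4-methylbenzenesulfonate
Product: 10 (2R)-1-[(2S,3S)-2-methyl-3-({[(4-methylphenyl)sulfonyl]oxy}methyl)oxiran-2-yl]but-3-en-2-yl 2-methylprop-2-enoate
Conditions: methacryloyl chloride, Et3N, DMAP (cat.), CH2Cl2, 0 °C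
Reagents that add atoms: methacryloyl chloride CC(=C)C(=O)Cl
Why: DMAP-catalysed O-acylation of the only free hydroxyl installs the second alkene for metathesis with retention at C5'.

Step 7
Reactants: 10 (2R)-1-[(2S,3S)-2-methyl-3-({[(4-methylphenyl)sulfonyl]oxy}methyl)oxiran-2-yl]but-3-en-2-yl 2-methylprop-2-enoate
Product: 11 [(2S,3S)-3-methyl-3-{[(2R)-4-methyl-5-oxo-2,5-dihydrofuran-2-yl]methyl}oxiran-2-yl]methyl 4-methylbenzenesulfonate
Conditions: Grubbs II (5 mol %), CH2Cl2 (5 mM), 40 °C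
Reagents that add atoms: none
Why: Ring-closing metathesis: the Ru carbene loads on the monosubstituted vinyl group and closes onto the methacrylate to give the α-methylbutenolide with loss of ethylene; epoxide and tosylate are inert.

Step 8
Reactants: 11 [(2S,3S)-3-methyl-3-{[(2R)-4-methyl-5-oxo-2,5-dihydrofuran-2-yl]methyl}oxiran-2-yl]methyl 4-methylbenzenesulfonate
Product: 12 [(2S,3S)-3-methyl-3-{[(2S,4S)-4-methyl-5-oxooxolan-2-yl]methyl}oxiran-2-yl]methyl 4-methylbenzenesulfonate
Conditions: H2 (3 atm), 5% Rh/Al2O3, EtOAc, rt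
Reagents that add atoms: none
Why: Heterogeneous hydrogenation delivers H2 to the butenolide face anti to the C5' substituent, placing the C7' methyl cis to the side chain (7'S); Rh/alumina avoids allylic C–O hydrogenolysis and double-bond migration.

Step 9
Reactants: 12 [(2S,3S)-3-methyl-3-{[(2S,4S)-4-methyl-5-oxooxolan-2-yl]methyl}oxiran-2-yl]methyl 4-methylbenzenesulfonate
Product: 13 (2S,3R)-2,3-dihydroxy-3-methyl-4-[(2S,4S)-4-methyl-5-oxooxolan-2-yl]butyl 4-methylbenzenesulfonate
Conditions: HClO4 (cat.), THF/H2O 3:1, 0 °C → rt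
Reagents that add atoms: water O
Why: Acid-catalysed epoxide hydrolysis: water attacks the protonated epoxide at the tertiary carbon (C2' is deactivated by CH2OTs) with inversion, turning the 2S,3S epoxide into the anti 2S,3R diol.

Step 10
Reactants: 14 2-methoxyresorcinol
Product: 16 2,4-dihydroxy-3-methoxybenzaldehyde, via aryl iminium chloride 15 (not isolated)
Conditions: POCl3, DMF, MeCN, −15 °C → rt; then H2O, 50 °C
Reagents that add atoms: N,N-dimethylformamide CN(C)C=O; water O
Why: Vilsmeier–Haack formylation occurs at the position ortho to one hydroxyl and para to the other (C4 = C6 by symmetry), and the iminium salt is hydrolysed on work-up.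

Step 11
Reactants: 16 2,4-dihydroxy-3-methoxybenzaldehyde
Product: 17 2-hydroxy-3-methoxy-4-(methoxymethoxy)benzaldehyde
Conditions: MOMCl (1.05 equiv), K2CO3, acetone, 0 °C → rt
Reagents that add atoms: chloromethyl methyl ether COCCl
Why: Williamson-type alkylation is selective for the 4-OH, which is the more acidic one and is not tied up in the hydrogen bond to the aldehyde.

Step 12
Reactants: 17 2-hydroxy-3-methoxy-4-(methoxymethoxy)benzaldehyde
Product: 18 6-ethenyl-2-methoxy-3-(methoxymethoxy)phenol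
Conditions: Ph3PCH3Br (2.5 equiv), KOtBu (2.5 equiv), THF, 0 °C → rt
Reagents that add atoms: methyltriphenylphosphonium bromide C[P+](c1ccccc1)(c1ccccc1)c1ccccc1.[Br-]
Why: Wittig methylenation with excess ylide (one equivalent is spent on the phenol) converts the aldehyde into the styrene.

Step 13
Reactants: 18 6-ethenyl-2-methoxy-3-(methoxymethoxy)phenol
Product: 19 6-ethenyl-2-methoxy-3-(methoxymethoxy)phenyl prop-2-enoate
Conditions: acryloyl chloride, Et3N, CH2Cl2, 0 °C
Reagents that add atoms: acryloyl chloride C=CC(=O)Cl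
Why: O-Acylation of the phenol gives the styrene/acrylate diene needed for metathesis.

Step 14
Reactants: 19 6-ethenyl-2-methoxy-3-(methoxymethoxy)phenyl prop-2-enoate
Product: 20 8-methoxy-7-(methoxymethoxy)-2H-chromen-2-one
Conditions: Grubbs II (3 mol %), CH2Cl2, 40 °C
Reagents that add atoms: none
Why: Ring-closing metathesis between the styrene and the acrylate closes the six-membered α-pyrone (coumarin) ring with loss of ethylene.

Step 15
Reactants: 20 8-methoxy-7-(methoxymethoxy)-2H-chromen-2-one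
Product: 21 7-hydroxy-8-methoxy-2H-chromen-2-one
Conditions: 3 M HCl, MeOH, 50 °C
Reagents that add atoms: none
Why: Acid-catalysed acetal cleavage removes the MOM group; the aryl methyl ether and the lactone are stable.

Step 16
Reactants: 13 (2S,3R)-2,3-dihydroxy-3-methyl-4-[(2S,4S)-4-methyl-5-oxooxolan-2-yl]butyl 4-methylbenzenesulfonate; 21 7-hydroxy-8-methoxy-2H-chromen-2-one
Product: 23 7-{[(2S,3R)-2,3-dihydroxy-3-methyl-4-[(2S,4S)-4-methyl-5-oxooxolan-2-yl]butyl]oxy}-8-methoxy-2H-chromen-2-one (target), via terminal epoxide 22 (not isolated)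
Conditions: K2CO3, DMF, 60 °C
Reagents that add atoms: none
Why: Under carbonate the 2'-alkoxide displaces the neighbouring tosylate to give the terminal epoxide, which the aryloxide opens at the unhindered CH2 (Williamson-type ether synthesis); no bond to C2' or C3' is broken, so both centres are retained.

## Compound list

1 | (R)-epichlorohydrin, (2R)-2-(chloromethyl)oxirane | ClC[C@H]1CO1 | starting material
2 | (2R)-1-chloro-5-(trimethylsilyl)pent-4-yn-2-ol | ClC[C@H](O)CC#C[Si](C)(C)C | intermediate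
3 | (2R)-2-[3-(trimethylsilyl)prop-2-yn-1-yl]oxirane | C1O[C@@H]1CC#C[Si](C)(C)C | intermediate (not isolated)
4 | (3R)-6-(trimethylsilyl)hex-1-en-5-yn-3-ol | C=C[C@H](O)CC#C[Si](C)(C)C | intermediate (not isolated)
5 | (3R)-hex-1-en-5-yn-3-ol | C=C[C@H](O)CC#C | intermediate
6 | [(1E,4R)-4-[(dimethylalumanyl)oxy]-2-methylhexa-1,5-dien-1-yl]dimethylalumane | C=C[C@H](O[Al](C)C)C/C(C)=C/[Al](C)C | intermediate (not isolated)
7 | (2E,5R)-3-methylhepta-2,6-diene-1,5-diol | C=C[C@H](O)C/C(C)=C/CO | intermediate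
8 | [(2S,3S)-3-[(2R)-2-hydroxybut-3-en-1-yl]-3-methyloxiran-2-yl]methanol | OC[C@@H]1O[C@@]1(C)C[C@@H](O)C=C | intermediate
9 | [(2S,3S)-3-[(2R)-2-hydroxybut-3-en-1-yl]-3-methyloxiran-2-yl]methyl 4-methylbenzenesulfonate | Cc1ccc(cc1)S(=O)(=O)OC[C@@H]1O[C@@]1(C)C[C@@H](O)C=C | intermediate
10 | (2R)-1-[(2S,3S)-2-methyl-3-({[(4-methylphenyl)sulfonyl]oxy}methyl)oxiran-2-yl]but-3-en-2-yl 2-methylprop-2-enoate | Cc1ccc(cc1)S(=O)(=O)OC[C@@H]1O[C@@]1(C)C[C@@H](OC(=O)C(C)=C)C=C | intermediate
11 | [(2S,3S)-3-methyl-3-{[(2R)-4-methyl-5-oxo-2,5-dihydrofuran-2-yl]methyl}oxiran-2-yl]methyl 4-methylbenzenesulfonate | Cc1ccc(cc1)S(=O)(=O)OC[C@@H]1O[C@@]1(C)C[C@H]2OC(=O)C(C)=C2 | intermediate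
12 | [(2S,3S)-3-methyl-3-{[(2S,4S)-4-methyl-5-oxooxolan-2-yl]methyl}oxiran-2-yl]methyl 4-methylbenzenesulfonate | Cc1ccc(cc1)S(=O)(=O)OC[C@@H]1O[C@@]1(C)C[C@@H]2C[C@H](C)C(=O)O2 | intermediate
13 | (2S,3R)-2,3-dihydroxy-3-methyl-4-[(2S,4S)-4-methyl-5-oxooxolan-2-yl]butyl 4-methylbenzenesulfonate | Cc1ccc(cc1)S(=O)(=O)OC[C@H](O)[C@](C)(O)C[C@@H]2C[C@H](C)C(=O)O2 | intermediate
14 | 2-methoxyresorcinol, 2-methoxybenzene-1,3-diol | COc1c(O)cccc1O | starting material
15 | [(2,4-dihydroxy-3-methoxyphenyl)methylidene]dimethylazanium chloride | C[N+](C)=Cc1ccc(O)c(OC)c1O.[Cl-] | intermediate (not isolated)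
16 | 2,4-dihydroxy-3-methoxybenzaldehyde | COc1c(O)ccc(C=O)c1O | intermediate
17 | 2-hydroxy-3-methoxy-4-(methoxymethoxy)benzaldehyde | COCOc1ccc(C=O)c(O)c1OC | intermediate
18 | 6-ethenyl-2-methoxy-3-(methoxymethoxy)phenol | COCOc1ccc(C=C)c(O)c1OC | intermediate
19 | 6-ethenyl-2-methoxy-3-(methoxymethoxy)phenyl prop-2-enoate | COCOc1ccc(C=C)c(OC(=O)C=C)c1OC | intermediate
20 | 8-methoxy-7-(methoxymethoxy)-2H-chromen-2-one | COCOc1ccc2ccc(=O)oc2c1OC | intermediate
21 | 7-hydroxy-8-methoxy-2H-chromen-2-one | COc1c(O)ccc2ccc(=O)oc12 | intermediate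
22 | (3S,5S)-5-[(2R)-2-hydroxy-2-[(2S)-oxiran-2-yl]propyl]-3-methyloxolan-2-one | C1O[C@@H]1[C@](C)(O)C[C@@H]2C[C@H](C)C(=O)O2 | intermediate (not isolated)
23 | 7-{[(2S,3R)-2,3-dihydroxy-3-methyl-4-[(2S,4S)-4-methyl-5-oxooxolan-2-yl]butyl]oxy}-8-methoxy-2H-chromen-2-one | COc1c(OC[C@H](O)[C@](C)(O)C[C@@H]2C[C@H](C)C(=O)O2)ccc2ccc(=O)oc12 | target

## Step count and risks

Total step count: 16. Longest linear sequence: 10 (steps 1–9, then step 16); the coumarin branch is steps 10–15. 10/16 = 0.63.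

**Step 3 (carboalumination and formaldehyde trapping on the unprotected enynol).** The alanate/paraformaldehyde trap can be low-yielding with an aluminium alkoxide present. The fallback sets out from 5 and comes back at 7. The same carboalumination is run, but alkenylalane 6 is quenched with iodine to give the isolable vinyl iodide (3R,5E)-6-iodo-5-methylhexa-1,5-dien-3-ol F1. C1' is then introduced by Pd-catalysed methoxycarbonylation (PdCl2(PPh3)2, CO 1 atm, MeOH, Et3N, 50 °C), which keeps the alkene geometry and gives methyl (2E,5R)-5-hydroxy-3-methylhepta-2,6-dienoate F2. Reduction with DIBAL-H (CH2Cl2, −78 °C) gives diol 7.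

**Step 9 (invertive hydrolysis at the tertiary epoxide carbon).** Partial SN1 character would erode the C3' configuration. The fallback sets out from 7 and comes back at 22, and so at 23; it moves the inversion to the secondary carbon C2'.
- Epoxidation of 7 with D-(−)-DET (limiting t-BuOOH, since the vinyl carbinol is now the matched partner) gives [(2R,3R)-3-[(2R)-2-hydroxybut-3-en-1-yl]-3-methyloxiran-2-yl]methanol F3.
- Both hydroxyls are acylated with methacryloyl chloride to give (2R)-1-[(2R,3R)-2-methyl-3-{[(2-methylprop-2-enoyl)oxy]methyl}oxiran-2-yl]but-3-en-2-yl 2-methylprop-2-enoate F4.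
- Grubbs II closes only the five-membered ring, giving [(2R,3R)-3-methyl-3-{[(2R)-4-methyl-5-oxo-2,5-dihydrofuran-2-yl]methyl}oxiran-2-yl]methyl 2-methylprop-2-enoate F5.
- Rh/Al2O3–H2 saturates the butenolide (cis) and the spare methacrylate, giving [(2R,3R)-3-methyl-3-{[(2S,4S)-4-methyl-5-oxooxolan-2-yl]methyl}oxiran-2-yl]methyl 2-methylpropanoate F6.
- K2CO3/MeOH at 0 °C removes the primary ester, giving (3S,5S)-5-{[(2R,3R)-3-(hydroxymethyl)-2-methyloxiran-2-yl]methyl}-3-methyloxolan-2-one F7.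
- F7 and 21 are heated with Cs2CO3 and catalytic KOtBu in DMF at 80 °C (aprotic Payne conditions). The C1' alkoxide attacks C2' with clean SN2 inversion to give terminal epoxide 22, which the aryloxide opens in the same flask to 23.

**Step 16 (ether-forming union).** Payne scrambling of epoxide 22 or oxetane formation could compete. The fallback sets out from 12 (with 21) and comes back at 23. The caesium aryloxide of 21 (Cs2CO3, DMF, 50 °C) displaces the primary tosylate of 12 directly, as with glycidyl tosylates, to give 8-methoxy-7-{[(2S,3S)-3-methyl-3-{[(2S,4S)-4-methyl-5-oxooxolan-2-yl]methyl}oxiran-2-yl]methoxy}-2H-chromen-2-one F8. The epoxide is then hydrolysed with inversion at C3' (HClO4 cat., THF/H2O) to give 23.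

## Further compounds

F1 | step 3 | (3R,5E)-6-iodo-5-methylhexa-1,5-dien-3-ol | C=C[C@H](O)C/C(C)=C/I
F2 | step 3 | methyl (2E,5R)-5-hydroxy-3-methylhepta-2,6-dienoate | C=C[C@H](O)C/C(C)=C/C(=O)OC
F3 | step 9 | [(2R,3R)-3-[(2R)-2-hydroxybut-3-en-1-yl]-3-methyloxiran-2-yl]methanol | OC[C@H]1O[C@]1(C)C[C@@H](O)C=C
F4 | step 9 | (2R)-1-[(2R,3R)-2-methyl-3-{[(2-methylprop-2-enoyl)oxy]methyl}oxiran-2-yl]but-3-en-2-yl 2-methylprop-2-enoate | CC(=C)C(=O)OC[C@H]1O[C@]1(C)C[C@@H](OC(=O)C(C)=C)C=C
F5 | step 9 | [(2R,3R)-3-methyl-3-{[(2R)-4-methyl-5-oxo-2,5-dihydrofuran-2-yl]methyl}oxiran-2-yl]methyl 2-methylprop-2-enoate | CC(=C)C(=O)OC[C@H]1O[C@]1(C)C[C@H]2OC(=O)C(C)=C2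
F6 | step 9 | [(2R,3R)-3-methyl-3-{[(2S,4S)-4-methyl-5-oxooxolan-2-yl]methyl}oxiran-2-yl]methyl 2-methylpropanoate | CC(C)C(=O)OC[C@H]1O[C@]1(C)C[C@@H]2C[C@H](C)C(=O)O2
F7 | step 9 | (3S,5S)-5-{[(2R,3R)-3-(hydroxymethyl)-2-methyloxiran-2-yl]methyl}-3-methyloxolan-2-one | OC[C@H]1O[C@]1(C)C[C@@H]2C[C@H](C)C(=O)O2
F8 | step 16 | 8-methoxy-7-{[(2S,3S)-3-methyl-3-{[(2S,4S)-4-methyl-5-oxooxolan-2-yl]methyl}oxiran-2-yl]methoxy}-2H-chromen-2-one | COc1c(OC[C@@H]3O[C@@]3(C)C[C@@H]4C[C@H](C)C(=O)O4)ccc2ccc(=O)oc12
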